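## Structural features

The target is the (R)-2-methylbutanoate of (−)-lariciresinol. It has one tetrahydrofuran ring (O1, C2, C3, C4, C5) with a 4-hydroxy-3-methoxyphenyl group on C2, an acyloxymethyl branch on C3 and a 4-hydroxy-3-methoxybenzyl group on C4; C5 is an unsubstituted OCH2. The three ring stereocentres are contiguous, (2R,3S,4S): aryl and CH2O are trans across C2–C3, CH2O and benzyl are cis across C3–C4. The fourth stereocentre (R) sits α to the ester carbonyl of the side chain and is remote from the ring. Fragile points are the C2–O1 bond (a p-oxygenated benzylic ether that acid can open, with epimerisation at C2 or Friedel–Crafts closure onto the other arene), the two free phenols (which compete with the primary alcohol in any acylation) and the ester with its enolisable α-centre. The real difficulty is stereochemical: three adjacent CH centres with no handle between them, and a 3,4-cis relation that is the less stable arrangement and must be set kinetically. The key step uses the fact that C2 is a benzylic carbinol carbon next to C3, whose exocyclic carbon can be a carboxyl, so C2–C3 is an aryl β-hydroxy ester unit. If C5 is also raised to the acyl level, O1–C5 is a lactone bond and the ring O1/C2–C5 is an aryl paraconate, available from an aroylsuccinate by reduction of its ketone.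

## Logic of the disconnections

**27 ⇒ 26.** The two phenolic O–H bonds are traced back to O–Si bonds. Keeping both phenols masked through the acylation means no step has to tell a primary alcohol from two phenols. The forward step must cleave two aryl silyl ethers without touching the ester, its α-centre or the benzylic ether, so buffered fluoride is needed.

**26 ⇒ 24 + 25.** The acyl C–O bond of the ester is cut. The side chain becomes a commercial chiral acid and the ring problem loses its fourth stereocentre. The coupling must not racemise the α-centre of 25, so a carbodiimide is used and not an acid chloride with amine base.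

**24 ⇒ 23.** The O–Si bond of the primary silyl ether is restored. This requires the alkyl silyl ether to differ in lability from the aryl silyl ethers, so an alkyl tert-butyldimethylsilyl ether stands beside aryl triisopropylsilyl ethers. The forward acid must be mild enough to spare C2–O1.

**23 ⇒ 21 (through 22).** The O1–C5 ether bond is cut. C5 is an unsubstituted CH2, so the C2 oxygen can displace a primary sulfonate without touching a stereocentre. The gain is an acyclic 1,4-diol with one primary and one secondary benzylic hydroxyl; the demand is activation of the primary one only.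

**21 ⇒ 20.** The two C5–H bonds are removed, so C5 returns to the acyl level and O1–C5 becomes a lactone bond. The lactone carbonyl is what makes C4 reactive in the steps before. The hydride must reduce a lactone and leave silyl ethers alone.

**20 ⇒ 19.** The C4–H bond and one benzylic C–H bond are removed to give an exocyclic alkene. The less stable 3,4-cis relation is best set by adding hydrogen to C4 from the face opposite the C3 branch. The C4 stereocentre disappears; the forward step needs high facial selectivity and no hydrogenolysis of the benzylic C2–O bond.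

**19 ⇒ 14 + 16 (through 17 and 18); 16 ⇒ 15.** The C4=C bond to the benzylic carbon is cut in the aldol sense, dividing the molecule into two halves of similar size that share one aromatic core. The lactone must have only one enolisable position, so the C3 branch has to be a protected CH2OH at this stage and not an ester. 16 comes from 15 by cutting one O–Si bond.

**14 ⇒ 13 ⇒ 12 ⇒ 11.** Functional group changes at the C3 branch: O–Si bond, then the C–H bonds of CH2OH back to a carboxylic acid, then the acid back to its tert-butyl ester. The branch has to be a carboxyl for the key step. One carboxyl carbon must later be reduced beside the other, which works if one is a free acid (reduced by borane) and the other a lactone; this requires two different esters in the precursor.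

**11 ⇒ 9 (through 10).** The O1–C5 acyl bond and the C2–H bond are cut. The ring and both stereocentres vanish, leaving a keto diester whose only stereocentre racemises freely. The forward reduction must choose one ketone face (catalyst) and one of two interconverting C3 configurations (dynamic kinetic resolution), and the hydroxyl must close on the ester that gives a five-membered ring.

**9 ⇒ 7 + 8.** The C3–C4 bond is cut (enolate alkylation), giving a β-keto ester and a two-carbon electrophile. The demand is clean mono-C-alkylation.

**7 ⇒ 3 + 4 (through 5 and 6).** The C2–C3 bond between the aryl ketone and its α-carbon is cut (acylation of a malonate half ester). The gain is a simple aromatic acid; the C-acylation must be mild and non-basic to keep the aryl silyl ether.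

**3 ⇒ 1 (through 2).** One O–Si bond is cut, leading to the commercial hydroxy acid.

## Other disconnections considered

**Alternative 1:** The cut is the C3–C4 ring bond together with one benzylic C–H bond. The precursor is the epoxy cinnamyl ether A1, whose only stereocentre of consequence is the C2 carbinol carbon.

- **Forward step:** Cp2TiCl (trivalent titanium, from Cp2TiCl2 and zinc) would open the terminal epoxide by electron transfer to a secondary C3 radical with a titanium alkoxide on the CH2O carbon. The radical would add 5-exo-trig to the styrene-type alkene, forming C3–C4, and a second equivalent would reduce the benzylic radical, which is protonated on work-up to give A2.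
- **In favour:** Ring, C3 and C4 arise in one step. A chair-like transition state with the C2 aryl group pseudo-equatorial should favour 2,3-trans/3,4-cis. The CH2OH appears free exactly where the acyl group goes, so A2 is only an acylation with 25 and a debenzylation away from 27.
- **Against:** Substrate-controlled radical diastereoselection is usually less clean than catalyst-controlled ionic steps, so C3/C4 isomers may have to be separated. The C2 centre of A1 would come from a kinetic resolution or an extra asymmetric step. Alkylating an alkoxide next to an epoxide invites epoxide migration. More than two equivalents of titanium reagent are consumed, and the final hydrogenolysis must spare the benzylic C2–O1 ether.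
- **Comparison:** On structure it is the better fit in one respect: the C3 branch enters at the alcohol oxidation level, whereas the chosen plan spends three steps bringing a carboxyl down. On step economy it is clearly better, at roughly half the length. On mechanism the chosen plan is better, because each stereocentre has its own strong control element and the absolute configuration comes from a catalyst acting on all of the material.

**Alternative 2:** The cuts are O1–C2, C3–C4 and the aryl–CH bond of the future benzyl group.

- **Forward step:** The alkoxide A4 would add to the arylidene malonate A3 (oxa-Michael). Zerovalent palladium (Pd2(dba)3 with a chiral bisphosphine) would insert into the C–I bond of A5, the arylpalladium iodide (divalent palladium) would activate the alkyne, the malonate carbon would attack anti in a 5-exo-dig closure (C3–C4), and reductive elimination would form the aryl–CH bond of A6.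
- **In favour:** Three simple components give the whole ring, all carbons and both aryl groups in one flask. The exocyclic benzylidene at C4 is the same device the chosen plan uses to set C4, so on that point the two are equal.
- **Against:** C2 is created in the reversible, uncatalysed oxa-Michael step, remote from palladium. The ligand could control it only by selecting between equilibrating adducts during cyclisation, which is not secured. C3 is a quaternary diester: one ester must be removed by hot halide-mediated dealkoxycarbonylation next to an alkene that can migrate into the ring, and C3 is then set only by protonation. Benzyl ethers also conflict with the alkene hydrogenation.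
- **Comparison:** On step economy and convergence it is the better plan. On structure the chosen plan is better, since every succinate carbon ends in the target and no carboxyl is discarded. On mechanism the chosen plan is better at C2 and C3 (catalyst control plus dynamic resolution) and equal at C4.

**Alternative 3:** The cuts are C2–C3 and C4–C5.

- **Forward step:** CsF would take the silyl group from the chloro ether A7 with loss of chloride to give the carbonyl ylide A8. A8 would add across the C=C bond of the furanone A9 on the face opposite the menthyloxy group to give the cis-fused bicycle A10.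
- **Correct name of A10:** The aryl-bearing carbon is bonded to the bridgehead next to the lactone carbonyl, so A10 is the 8-aryl-4-menthyloxy-3,7-dioxabicyclo[3.3.0]octan-2-one. Only this regiochemistry puts the carboxyl carbon on C3 of the target.
- **In favour:** The suprafacial cycloaddition makes the two bridgehead hydrogens cis, which is exactly the 3,4-cis relation. The absolute configuration comes from an inexpensive, crystalline dipolarophile with a dependable facial bias. The ether ring forms directly at the right oxidation level, so no lactone-to-ether adjustment is needed.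
- **Against:** The ylide is unsymmetrical, so neither the regiochemistry (aryl carbon to C3) nor the exo orientation of the aryl group (the C2 configuration) is secured. A7 is moisture-sensitive. After the key step the acetal must be unmasked and the second aryl group attached by organometallic addition and benzylic deoxygenation beside another sensitive benzylic ether. The auxiliary is stoichiometric, though recoverable.
- **Comparison:** On structure the two plans are equal: both read the C3 branch as a carboxyl. On mechanism the alternative is better at C3/C4 (concerted, no face-selective hydrogenation) and worse at C2. On step economy it is about equal to slightly better.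

Key step: step 4

Remark on the chemistry: the C3 hydroxymethyl group is protected as a tert-butyldimethylsilyl ether and the phenols as triisopropylsilyl ethers, so that dilute acid frees the alcohol alone and the ester is attached before the phenols are released. Potassium mono-tert-butyl malonate (4) and both silyl chlorides are taken as commercial. Ring numbering O1, C2 (aryl), C3 (CH2O branch), C4 (benzyl), C5 is used throughout. Ar = 3-methoxy-4-[(triisopropylsilyl)oxy]phenyl.

## Steps

Step 1
Reactants: 1 vanillic acid (4-hydroxy-3-methoxybenzoic acid)
Product: 3 3-methoxy-4-[(triisopropylsilyl)oxy]benzoic acid, via bis-silylated vanillic acid 2 (not isolated)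
Conditions: iPr3SiCl (2.2 equiv), imidazole, DMF, rt; then AcOH/THF/H2O, rt
Reagents that add atoms: triisopropylsilyl chloride, CC(C)[Si](Cl)(C(C)C)C(C)C
Why: Imidazole-promoted silylation caps both the phenol and the carboxyl group; the silyl ester is far more labile than the aryl silyl ether and is hydrolysed by aqueous acetic acid, leaving the aryl triisopropylsilyl ether that should survive every later step.

Step 2
Reactants: 3 3-methoxy-4-[(triisopropylsilyl)oxy]benzoic acid; 4 potassium 3-tert-butoxy-3-oxopropanoate
Product: 7 tert-butyl 3-Ar-3-oxopropanoate, via acyl imidazolide 5 (not isolated), via acylmalonic half ester 6 (not isolated)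
Conditions: CDI, THF, rt; then 4, MgCl2, Et3N, MeCN, rt to 40 °C; cold 1 M HCl
Reagents that add atoms: none
Why: Decarboxylative C-acylation of a magnesium malonate half ester (Claisen-type): the imidazolide acylates the chelated enolate and the acylmalonate loses CO2, so the tert-butyl β-keto ester should form without strong base and without harm to the aryl silyl ether.

Step 3
Reactants: 7 tert-butyl 3-Ar-3-oxopropanoate; 8 methyl bromoacetate
Product: 9 1-tert-butyl 4-methyl 2-(3-methoxy-4-[(triisopropylsilyl)oxy]benzoyl)butanedioate (racemic)
Conditions: NaH (1.0 equiv), THF, 0 °C; then 8, 0 °C to rt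
Reagents that add atoms: none
Why: SN2 C-alkylation of the stabilised sodium enolate with an activated primary bromide; one equivalent of base and of bromide limits double alkylation, and the new stereocentre is racemic and labile on purpose.

Step 4
Reactants: 9 1-tert-butyl 4-methyl 2-aroylbutanedioate (racemic)
Product: 11 tert-butyl (2R,3R)-2-Ar-5-oxotetrahydrofuran-3-carboxylate, via hydroxy diester 10 (not isolated)
Conditions: RuCl(p-cymene)[(R,R)-TsDPEN] (1 mol %), HCO2H/Et3N (5:2), DMF, 40 °C; then PPTS (cat.), PhMe, 60 °C
Reagents that add atoms: none
Why: In HCO2H/Et3N the divalent ruthenium chloride precatalyst becomes a ruthenium hydride with an N–H group, which passes hydride to the carbonyl carbon and a proton to oxygen through a six-membered outer-sphere transition state while formate leaves as CO2; the closest known reaction type is asymmetric transfer hydrogenation of α-substituted β-keto esters with dynamic kinetic resolution and lactonisation. The ketone aryl ring is held against the η6-arene by a CH/π contact, so the (R,R)-ligand should deliver hydride to the Si face and make C2 R, the same sense as for simple aryl alkyl ketones. C3 of 9 lies between the ketone and the tert-butyl ester and epimerises through its enol much faster than reduction occurs, and the enantiomer that keeps its CH2CO2Me branch away from the incoming hydride should react faster, so the racemate should funnel into the syn hydroxy diester 10 with C3 R. The C2 hydroxyl then attacks the methyl ester in a 5-exo-trig acyl substitution that forms O1–C5 and closes the only ring; the tert-butyl ester is hindered and could only give a β-lactone. The syn relation of 10 maps onto the 2,3-trans lactone, which is also the more stable isomer, and since C3 of 11 stays α to an ester any cis lactone can be equilibrated to trans with a trace of amidine base. The step needs selectivity for the ketone over two esters and an aryl silyl ether, which the hydride-transfer mechanism secures, and fast racemisation, which the doubly activated C3–H secures.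

Step 5
Reactants: 11 tert-butyl (2R,3R)-2-Ar-5-oxotetrahydrofuran-3-carboxylate
Product: 12 (2R,3R)-2-Ar-5-oxotetrahydrofuran-3-carboxylic acid
Conditions: CF3CO2H/CH2Cl2 (1:4), 0 °C to rt
Reagents that add atoms: none
Why: Acidolysis of the tert-butyl ester with loss of isobutene frees the C3 carboxylic acid; lactone and aryl silyl ether should be stable, and a reversible ionisation at the benzylic C2–O bond would only re-close to the more stable trans lactone.

Step 6
Reactants: 12 (2R,3R)-2-Ar-5-oxotetrahydrofuran-3-carboxylic acid
Product: 13 (4S,5R)-4-(hydroxymethyl)-5-Ar-dihydrofuran-2(3H)-one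
Conditions: BH3·SMe2, THF, 0 °C to rt; MeOH
Reagents that add atoms: none
Why: Borane reduces a carboxylic acid through its acyloxyborane much faster than a lactone, so only the C3 carboxyl should become CH2OH; no stereocentre is touched, and the descriptor at C3 changes only because the branch loses CIP priority.

Step 7
Reactants: 13 (4S,5R)-4-(hydroxymethyl)-5-Ar-dihydrofuran-2(3H)-one
Product: 14 (4S,5R)-4-{[(tert-butyldimethylsilyl)oxy]methyl}-5-Ar-dihydrofuran-2(3H)-one
Conditions: tBuMe2SiCl, imidazole, CH2Cl2, 0 °C
Reagents that add atoms: tert-butyldimethylsilyl chloride, CC(C)(C)[Si](C)(C)Cl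
Why: Neutral silylation of the primary alcohol, carried out at once on crude 13 so that the free hydroxyl has no time to translactonise; this silyl ether can later be removed by dilute acid while the aryl silyl ethers stay.

Step 8
Reactants: 15 vanillin
Product: 16 3-methoxy-4-[(triisopropylsilyl)oxy]benzaldehyde
Conditions: iPr3SiCl, imidazole, DMF, rt
Reagents that add atoms: triisopropylsilyl chloride, CC(C)[Si](Cl)(C(C)C)C(C)C
Why: Standard phenol silylation; the same group is used on both aryl rings so that both phenols are freed together in the last step.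

Step 9
Reactants: 14 (4S,5R)-4-{[(tert-butyldimethylsilyl)oxy]methyl}-5-Ar-dihydrofuran-2(3H)-one; 16 3-methoxy-4-[(triisopropylsilyl)oxy]benzaldehyde
Product: 17 (3S,4S,5R)-4-{[(tert-butyldimethylsilyl)oxy]methyl}-3-[hydroxy(Ar)methyl]-5-Ar-dihydrofuran-2(3H)-one (both carbinol epimers)
Conditions: LiN(SiMe3)2, THF, −78 °C; then 16, −78 °C; aq. NH4Cl
Reagents that add atoms: none
Why: Lactone 14 has a single enolisable position (C4 of the target), so one lithium enolate forms and adds to the non-enolisable aldehyde (aldol addition) anti to the C3 branch; carbinol epimers and any C4 epimer converge in the next step.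

Step 10
Reactants: 17 aldol adduct
Product: 19 (3E,4S,5R)-4-{[(tert-butyldimethylsilyl)oxy]methyl}-3-(Ar-methylidene)-5-Ar-dihydrofuran-2(3H)-one, via benzylic mesylate 18 (not isolated)
Conditions: MsCl, Et3N, CH2Cl2, 0 °C; then DBU, 0 °C to rt
Reagents that add atoms: none
Why: Mesylation of the benzylic alcohol and E1cB elimination through the lactone enolate should give the conjugated benzylidene lactone, expected as the E isomer; either alkene isomer leads to the same product after reduction, and short exposure to base limits γ-deprotonation.

Step 11
Reactants: 19 benzylidene lactone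
Product: 20 (3S,4S,5R)-4-{[(tert-butyldimethylsilyl)oxy]methyl}-3-(Ar-methyl)-5-Ar-dihydrofuran-2(3H)-one
Conditions: H2 (1 atm), 5% Pd/C, EtOAc, rt
Reagents that add atoms: none
Why: Heterogeneous syn-hydrogenation of the exocyclic enoate: allylic 1,3-strain with the arylidene group pushes the C3 CH2OSi group pseudoaxial so that it blocks one face, and hydrogen should add to the other face, placing the benzyl group cis to the C3 branch (C4 S); neutral ethyl acetate at 1 atm is chosen to avoid hydrogenolysis of the benzylic lactone C–O bond.

Step 12
Reactants: 20 cis-benzyl lactone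
Product: 21 (1R,2S,3S)-2-{[(tert-butyldimethylsilyl)oxy]methyl}-1-Ar-3-(Ar-methyl)butane-1,4-diol
Conditions: LiBH4, THF, 0 °C to rt
Reagents that add atoms: none
Why: Hydride reduction of the lactone to the 1,4-diol; LiBH4 reduces lactones readily, is too weakly basic to epimerise C4 and should leave alkyl and aryl silyl ethers untouched.

Step 13
Reactants: 21 diol
Product: 23 tert-butyl{[(2R,3S,4S)-2-Ar-4-(Ar-methyl)tetrahydrofuran-3-yl]methoxy}dimethylsilane, via primary tosylate 22 (not isolated)
Conditions: TsCl (1.1 equiv), Et3N, DMAP (cat.), CH2Cl2, 0 °C; then NaH, THF, 0 °C to rt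
Reagents that add atoms: none
Why: Sulfonylation should be selective for the unhindered primary hydroxyl over the secondary benzylic one, and the C2 alkoxide then displaces the tosylate in a 5-exo-tet Williamson etherification; the C2–O bond is never broken, so C2 keeps its R configuration.

Step 14
Reactants: 23 fully silylated tetrahydrofuran
Product: 24 [(2R,3S,4S)-2-Ar-4-(Ar-methyl)tetrahydrofuran-3-yl]methanol
Conditions: camphor-10-sulfonic acid (10 mol %), MeOH/CH2Cl2 (1:1), 0 °C
Reagents that add atoms: none
Why: Acid-catalysed methanolysis cleaves a primary alkyl silyl ether far faster than hindered aryl triisopropylsilyl ethers, so only the C3 hydroxymethyl group is exposed; catalytic acid at 0 °C should be too weak to ionise the benzylic ether.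

Step 15
Reactants: 24 primary alcohol; 25 (R)-2-methylbutanoic acid
Product: 26 [(2R,3S,4S)-2-Ar-4-(Ar-methyl)tetrahydrofuran-3-yl]methyl (2R)-2-methylbutanoate
Conditions: EDC·HCl, DMAP (cat.), CH2Cl2, 0 °C to rt
Reagents that add atoms: none
Why: Carbodiimide/DMAP (Steglich) esterification of the only free hydroxyl; activation as O-acylisourea and acylpyridinium avoids the ketene pathway of acid chlorides, so the α-stereocentre of 25 should be retained.

Step 16
Reactants: 26 bis-silylated ester
Product: 27 [(2R,3S,4S)-2-(4-hydroxy-3-methoxyphenyl)-4-(4-hydroxy-3-methoxybenzyl)tetrahydrofuran-3-yl]methyl (2R)-2-methylbutanoate (target)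
Conditions: Bu4NF, AcOH (1:1), THF, 0 °C
Reagents that add atoms: none
Why: Fluoride cleaves both aryl Si–O bonds (strong Si–F bond, phenoxide leaving group); acetic acid buffers the phenoxides so that neither the ester nor the p-hydroxybenzylic ether is exposed to base.

## Compound list

1 | vanillic acid | OC(=O)c1ccc(O)c(OC)c1 | starting material
2 | triisopropylsilyl 3-methoxy-4-[(triisopropylsilyl)oxy]benzoate | CC(C)[Si](OC(=O)c1ccc(O[Si](C(C)C)(C(C)C)C(C)C)c(OC)c1)(C(C)C)C(C)C | intermediate (not isolated)
3 | 3-methoxy-4-[(triisopropylsilyl)oxy]benzoic acid | OC(=O)c1ccc(O[Si](C(C)C)(C(C)C)C(C)C)c(OC)c1 | intermediate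
4 | potassium 3-tert-butoxy-3-oxopropanoate | [K+].[O-]C(=O)CC(=O)OC(C)(C)C | starting material
5 | 1-{3-methoxy-4-[(triisopropylsilyl)oxy]benzoyl}imidazole | O=C(c1ccc(O[Si](C(C)C)(C(C)C)C(C)C)c(OC)c1)n1ccnc1 | intermediate (not isolated)
6 | 2-(tert-butoxycarbonyl)-3-Ar-3-oxopropanoic acid (magnesium chelate) | OC(=O)C(C(=O)OC(C)(C)C)C(=O)c1ccc(O[Si](C(C)C)(C(C)C)C(C)C)c(OC)c1 | intermediate (not isolated)
7 | tert-butyl 3-Ar-3-oxopropanoate | CC(C)(C)OC(=O)CC(=O)c1ccc(O[Si](C(C)C)(C(C)C)C(C)C)c(OC)c1 | intermediate
8 | methyl bromoacetate | COC(=O)CBr | starting material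
9 | 1-tert-butyl 4-methyl 2-{3-methoxy-4-[(triisopropylsilyl)oxy]benzoyl}butanedioate (racemic) | COC(=O)CC(C(=O)c1ccc(O[Si](C(C)C)(C(C)C)C(C)C)c(OC)c1)C(=O)OC(C)(C)C | intermediate
10 | 1-tert-butyl 4-methyl (2R)-2-[(R)-hydroxy(Ar)methyl]butanedioate | CC(C)(C)OC(=O)[C@H](CC(=O)OC)[C@@H](O)c1ccc(O[Si](C(C)C)(C(C)C)C(C)C)c(OC)c1 | intermediate (not isolated)
11 | tert-butyl (2R,3R)-2-Ar-5-oxotetrahydrofuran-3-carboxylate | CC(C)(C)OC(=O)[C@@H]1CC(=O)O[C@H]1c1ccc(O[Si](C(C)C)(C(C)C)C(C)C)c(OC)c1 | intermediate
12 | (2R,3R)-2-Ar-5-oxotetrahydrofuran-3-carboxylic acid | OC(=O)[C@@H]1CC(=O)O[C@H]1c1ccc(O[Si](C(C)C)(C(C)C)C(C)C)c(OC)c1 | intermediate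
13 | (4S,5R)-4-(hydroxymethyl)-5-Ar-dihydrofuran-2(3H)-one | OC[C@@H]1CC(=O)O[C@H]1c1ccc(O[Si](C(C)C)(C(C)C)C(C)C)c(OC)c1 | intermediate
14 | (4S,5R)-4-{[(tert-butyldimethylsilyl)oxy]methyl}-5-Ar-dihydrofuran-2(3H)-one | CC(C)(C)[Si](C)(C)OC[C@@H]1CC(=O)O[C@H]1c1ccc(O[Si](C(C)C)(C(C)C)C(C)C)c(OC)c1 | intermediate
15 | vanillin | O=Cc1ccc(O)c(OC)c1 | starting material
16 | 3-methoxy-4-[(triisopropylsilyl)oxy]benzaldehyde | O=Cc1ccc(O[Si](C(C)C)(C(C)C)C(C)C)c(OC)c1 | intermediate
17 | (3S,4S,5R)-4-{[(tert-butyldimethylsilyl)oxy]methyl}-3-[hydroxy(Ar)methyl]-5-Ar-dihydrofuran-2(3H)-one (both carbinol epimers) | CC(C)(C)[Si](C)(C)OC[C@@H]1[C@@H](C(O)c2ccc(O[Si](C(C)C)(C(C)C)C(C)C)c(OC)c2)C(=O)O[C@H]1c1ccc(O[Si](C(C)C)(C(C)C)C(C)C)c(OC)c1 | intermediate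
18 | methanesulfonate of 17 at the benzylic hydroxyl | CC(C)(C)[Si](C)(C)OC[C@@H]1[C@@H](C(OS(C)(=O)=O)c2ccc(O[Si](C(C)C)(C(C)C)C(C)C)c(OC)c2)C(=O)O[C@H]1c1ccc(O[Si](C(C)C)(C(C)C)C(C)C)c(OC)c1 | intermediate (not isolated)
19 | (3E,4S,5R)-4-{[(tert-butyldimethylsilyl)oxy]methyl}-3-(Ar-methylidene)-5-Ar-dihydrofuran-2(3H)-one | CC(C)(C)[Si](C)(C)OC[C@@H]1/C(=C\c2ccc(O[Si](C(C)C)(C(C)C)C(C)C)c(OC)c2)C(=O)O[C@H]1c1ccc(O[Si](C(C)C)(C(C)C)C(C)C)c(OC)c1 | intermediate
20 | (3S,4S,5R)-4-{[(tert-butyldimethylsilyl)oxy]methyl}-3-(Ar-methyl)-5-Ar-dihydrofuran-2(3H)-one | CC(C)(C)[Si](C)(C)OC[C@@H]1[C@H](Cc2ccc(O[Si](C(C)C)(C(C)C)C(C)C)c(OC)c2)C(=O)O[C@H]1c1ccc(O[Si](C(C)C)(C(C)C)C(C)C)c(OC)c1 | intermediate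
21 | (1R,2S,3S)-2-{[(tert-butyldimethylsilyl)oxy]methyl}-1-Ar-3-(Ar-methyl)butane-1,4-diol | CC(C)(C)[Si](C)(C)OC[C@H]([C@H](Cc2ccc(O[Si](C(C)C)(C(C)C)C(C)C)c(OC)c2)CO)[C@@H](O)c1ccc(O[Si](C(C)C)(C(C)C)C(C)C)c(OC)c1 | intermediate
22 | (2S,3S,4R)-3-{[(tert-butyldimethylsilyl)oxy]methyl}-4-hydroxy-4-Ar-2-(Ar-methyl)butyl 4-methylbenzenesulfonate | CC(C)(C)[Si](C)(C)OC[C@H]([C@H](Cc2ccc(O[Si](C(C)C)(C(C)C)C(C)C)c(OC)c2)COS(=O)(=O)c3ccc(C)cc3)[C@@H](O)c1ccc(O[Si](C(C)C)(C(C)C)C(C)C)c(OC)c1 | intermediate (not isolated)
23 | tert-butyl{[(2R,3S,4S)-2-Ar-4-(Ar-methyl)tetrahydrofuran-3-yl]methoxy}dimethylsilane | CC(C)(C)[Si](C)(C)OC[C@@H]1[C@H](Cc2ccc(O[Si](C(C)C)(C(C)C)C(C)C)c(OC)c2)CO[C@H]1c1ccc(O[Si](C(C)C)(C(C)C)C(C)C)c(OC)c1 | intermediate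
24 | [(2R,3S,4S)-2-Ar-4-(Ar-methyl)tetrahydrofuran-3-yl]methanol | OC[C@@H]1[C@H](Cc2ccc(O[Si](C(C)C)(C(C)C)C(C)C)c(OC)c2)CO[C@H]1c1ccc(O[Si](C(C)C)(C(C)C)C(C)C)c(OC)c1 | intermediate
25 | (R)-2-methylbutanoic acid | CC[C@@H](C)C(=O)O | starting material
26 | [(2R,3S,4S)-2-Ar-4-(Ar-methyl)tetrahydrofuran-3-yl]methyl (2R)-2-methylbutanoate | CC[C@@H](C)C(=O)OC[C@@H]1[C@H](Cc2ccc(O[Si](C(C)C)(C(C)C)C(C)C)c(OC)c2)CO[C@H]1c1ccc(O[Si](C(C)C)(C(C)C)C(C)C)c(OC)c1 | intermediate
27 | [(2R,3S,4S)-2-(4-hydroxy-3-methoxyphenyl)-4-(4-hydroxy-3-methoxybenzyl)tetrahydrofuran-3-yl]methyl (2R)-2-methylbutanoate | CC[C@@H](C)C(=O)OC[C@@H]1[C@H](Cc2ccc(O)c(OC)c2)CO[C@H]1c1ccc(O)c(OC)c1 | target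

## Step count and least certain steps

Total step count: 16. Longest linear sequence: 15 steps (steps 1–7 and 9–16, from 1 to 27); step 8 is a one-step side branch.

**Step 4 (key step).** Three things may go wrong.
- The dynamic resolution may lose diastereocontrol, because the flexible CH2CO2Me branch may not differentiate the two C3 configurations strongly, leaving some cis lactone.
- Hydride transfer to the electron-rich aryl ketone may be slow.
- If base is used to equilibrate cis to trans, the C3 enolate may expel the C2 carboxylate (β-elimination with ring opening) instead of simply reprotonating.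

Fallback: set both centres by an auxiliary-controlled aldol reaction, setting out from 16 and returning at 12. The succinyl imide tert-butyl 4-[(4R)-4-benzyl-2-oxo-1,3-oxazolidin-3-yl]-4-oxobutanoate F1 (from the lithiated oxazolidinone and the pivaloyl mixed anhydride of mono-tert-butyl succinate) would be enolised at the imide side with Bu2BOTf and iPr2NEt and added to 16 (Evans syn-aldol, Zimmerman–Traxler chair) to give the syn adduct F2, with both new centres R. CF3CO2H would cleave the tert-butyl ester and close the trans lactone imide F3. LiOH/H2O2 would then remove the auxiliary to give 12, and the route continues with step 6.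

**Step 11.** Facial selectivity may be poor, because the C2 aryl group lies on the face that must accept hydrogen, and the benzylic lactone C–O bond may undergo hydrogenolysis on palladium.

Fallback: form the C4–benzyl bond by alkylation and set C4 by kinetic protonation, setting out from 14 (with 16 as the source of the electrophile) and returning at 20. 16 would be reduced with NaBH4 to the benzyl alcohol F4 and converted with CBr4/PPh3 (Appel reaction) to the benzyl bromide F5. The lithium enolate of 14 (LiN(SiMe3)2, THF, −78 °C) would be alkylated by F5 anti to the C3 branch to give the 3,4-trans lactone F6. F6 would be deprotonated again with LiN(iPr)2 at −78 °C and the enolate quenched with the bulky proton donor 2,6-di-tert-butyl-4-methylphenol, which should protonate anti to the C3 branch and give the cis lactone 20. No hydrogen or palladium is involved.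

**Step 13.** The benzylic hydroxyl may be sulfonylated in competition, followed by ionisation at C2 (loss of configuration or elimination), or double tosylation may occur.

Fallback: keep O1–C5 intact and remove only the carbonyl oxygen, setting out from 20 and returning at 23. iBu2AlH at −78 °C would reduce the lactone to the lactol F7, and Et3SiH with BF3·OEt2 at −78 °C would reduce the derived oxocarbenium ion at C5 to the ether 23, so that no hydroxyl has to be activated.

**Step 14.** The acid may open the benzylic C2–O1 bond (epimerisation at C2 or Friedel–Crafts closure onto the other arene), or the aryl silyl ethers may be partly lost.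

Fallback: give up the orthogonal deprotection, setting out from 23 and returning at 27. Excess Bu4NF would remove all three silyl groups to give (−)-lariciresinol F8. A Mitsunobu esterification (PPh3, DIAD, 25, THF, 0 °C) would then acylate the primary alcohol chemoselectively: the carboxylic acid, far more acidic than the phenols, is the pronucleophile, and only the aliphatic hydroxyl is activated as the alkoxyphosphonium ion.

## Further compounds

F1 | step 4 | tert-butyl 4-[(4R)-4-benzyl-2-oxo-1,3-oxazolidin-3-yl]-4-oxobutanoate | CC(C)(C)OC(=O)CCC(=O)N1[C@H](Cc2ccccc2)COC1=O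
F2 | step 4 | tert-butyl (3R,4R)-3-{[(4R)-4-benzyl-2-oxo-1,3-oxazolidin-3-yl]carbonyl}-4-hydroxy-4-Ar-butanoate | O=C(N1[C@H](Cc2ccccc2)COC1=O)[C@H](CC(=O)OC(C)(C)C)[C@@H](O)c1ccc(O[Si](C(C)C)(C(C)C)C(C)C)c(OC)c1
F3 | step 4 | (4R)-4-benzyl-3-{[(2R,3R)-2-Ar-5-oxotetrahydrofuran-3-yl]carbonyl}-1,3-oxazolidin-2-one | O=C(N1[C@H](Cc2ccccc2)COC1=O)[C@@H]1CC(=O)O[C@H]1c1ccc(O[Si](C(C)C)(C(C)C)C(C)C)c(OC)c1
F4 | step 11 | {3-methoxy-4-[(triisopropylsilyl)oxy]phenyl}methanol | OCc1ccc(O[Si](C(C)C)(C(C)C)C(C)C)c(OC)c1
F5 | step 11 | [4-(bromomethyl)-2-methoxyphenoxy]triisopropylsilane | BrCc1ccc(O[Si](C(C)C)(C(C)C)C(C)C)c(OC)c1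
F6 | step 11 | (3R,4S,5R)-4-{[(tert-butyldimethylsilyl)oxy]methyl}-3-(Ar-methyl)-5-Ar-dihydrofuran-2(3H)-one | CC(C)(C)[Si](C)(C)OC[C@@H]1[C@@H](Cc2ccc(O[Si](C(C)C)(C(C)C)C(C)C)c(OC)c2)C(=O)O[C@H]1c1ccc(O[Si](C(C)C)(C(C)C)C(C)C)c(OC)c1
F7 | step 13 | (3S,4S,5R)-4-{[(tert-butyldimethylsilyl)oxy]methyl}-3-(Ar-methyl)-5-Ar-tetrahydrofuran-2-ol (both anomers) | CC(C)(C)[Si](C)(C)OC[C@@H]1[C@H](Cc2ccc(O[Si](C(C)C)(C(C)C)C(C)C)c(OC)c2)C(O)O[C@H]1c1ccc(O[Si](C(C)C)(C(C)C)C(C)C)c(OC)c1
F8 | step 14 | (−)-lariciresinol | OC[C@@H]1[C@H](Cc2ccc(O)c(OC)c2)CO[C@H]1c1ccc(O)c(OC)c1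
A1 | alternative 1 | 2-{(S)-[4-(benzyloxy)-3-methoxyphenyl]{[(2E)-3-[4-(benzyloxy)-3-methoxyphenyl]prop-2-en-1-yl]oxy}methyl}oxirane (either oxirane epimer) | C1OC1[C@@H](OC/C=C/c2ccc(OCc3ccccc3)c(OC)c2)c4ccc(OCc5ccccc5)c(OC)c4
A2 | alternative 1 | di-O-benzyl-(−)-lariciresinol | OC[C@@H]1[C@H](Cc2ccc(OCc3ccccc3)c(OC)c2)CO[C@H]1c4ccc(OCc5ccccc5)c(OC)c4
A3 | alternative 2 | diethyl 2-[4-(benzyloxy)-3-methoxybenzylidene]propanedioate | CCOC(=O)C(=Cc1ccc(OCc2ccccc2)c(OC)c1)C(=O)OCC
A4 | alternative 2 | sodium prop-2-yn-1-olate | [Na+].[O-]CC#C
A5 | alternative 2 | 1-(benzyloxy)-4-iodo-2-methoxybenzene | COc1cc(I)ccc1OCc1ccccc1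
A6 | alternative 2 | diethyl (4Z)-2-[4-(benzyloxy)-3-methoxyphenyl]-4-[4-(benzyloxy)-3-methoxybenzylidene]dihydrofuran-3,3(2H)-dicarboxylate | CCOC(=O)C1(C(=O)OCC)/C(=C/c2ccc(OCc3ccccc3)c(OC)c2)CO[C@H]1c4ccc(OCc5ccccc5)c(OC)c4
A7 | alternative 3 | ({chloro[4-(benzyloxy)-3-methoxyphenyl]methoxy}methyl)trimethylsilane | C[Si](C)(C)COC(Cl)c1ccc(OCc2ccccc2)c(OC)c1
A8 | alternative 3 | carbonyl ylide from 4-(benzyloxy)-3-methoxybenzaldehyde and methylene | [CH2-][O+]=Cc1ccc(OCc2ccccc2)c(OC)c1
A9 | alternative 3 | (5R)-5-[(1R,2S,5R)-menthyloxy]furan-2(5H)-one | O1C(=O)C=C[C@@H]1O[C@@H]2C[C@H](C)CC[C@H]2C(C)C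
A10 | alternative 3 | cis-fused 8-[4-(benzyloxy)-3-methoxyphenyl]-4-[(1R,2S,5R)-menthyloxy]-3,7-dioxabicyclo[3.3.0]octan-2-one | O1C(=O)[C@@H]2[C@H]([C@@H]1O[C@@H]3C[C@H](C)CC[C@H]3C(C)C)CO[C@H]2c4ccc(OCc5ccccc5)c(OC)c4
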